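The cyclononene is traced back to a cyclopentene. In the nine-membered ring the methylidene-bearing carbon and the C(CH3)OH carbon, both carbonyl-derived, stand 1,6 along the arc CH–CH–CH2–CH2 and 1,5 along the cis-alkene arc. This is the retron of an oxy-Cope ring expansion of a 1,2-dioxygenated cis-1,2-dialkenylcyclopent-3-ene. In one flask the alkoxide of such a diol mono-TIPS ether joins its vinyl CH2 to the alkenyl CH next to the quaternary oxolane carbon and breaks the cyclopentene C1–C2 bond. The alkene stays cis and the two carbonyl positions emerge differentiated (enolate, silyl dienol ether). Formaldehyde capture sets the trans ring fusion. The precursor holds no medium ring and no oxolane.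

Key step: step 12

Assumption: the ligand antipode in step 2 and the glycidate antipode in step 5 are taken to be those that deliver the drawn configurations; both antipodes of each are commercial.

Step 1
Reactants: 1 3-methylbut-2-enal; 2 ethyl 2-oxo-3-(triphenyl-λ5-phosphanylidene)propanoate
Product: 3 ethyl (3E)-6-methyl-2-oxohepta-3,5-dienoate
Conditions: CH2Cl2, rt to 40 °C
Reagents that add atoms: none
Why: Wittig olefination with a stabilised acyl ylide should give the (E)-alkene and leaves the trisubstituted alkene of 1 untouched.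

Step 2
Reactants: 3 ethyl (3E)-6-methyl-2-oxohepta-3,5-dienoate; 4 ethynyl(trimethyl)silane
Product: 5 ethyl (2R,3E)-2-hydroxy-6-methyl-2-[(trimethylsilyl)ethynyl]hepta-3,5-dienoate
Conditions: Zn(OTf)2, threo-2-(dimethylamino)-1-(4-nitrophenyl)-3-(tert-butyldimethylsilyloxy)propan-1-ol (the enantiomer that delivers the (2R) product), Et3N, toluene, 50–70 °C
Reagents that add atoms: none
Why: Zinc acetylide addition of the Carreira type, known to extend to α-keto esters, attacks the activated ketone in 1,2-fashion, and the amino alcohol bound to zinc sets the tertiary carbinol centre as (R).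

Step 3
Reactants: 5 ethyl (2R,3E)-2-hydroxy-6-methyl-2-[(trimethylsilyl)ethynyl]hepta-3,5-dienoate
Product: 7 (2R,3E)-2-ethynyl-6-methylhepta-3,5-diene-1,2-diol, via silylated diol 6 (not isolated)
Conditions: NaBH4, MeOH, 0 °C to rt; then K2CO3 (cat.), rt
Reagents that add atoms: none
Why: Borohydride reduction of an α-hydroxy ester, followed by methanolysis of the alkynyl C–Si bond in the same flask, touches neither the diene, the alkyne nor the stereocentre.

Step 4
Reactants: 7 (2R,3E)-2-ethynyl-6-methylhepta-3,5-diene-1,2-diol
Product: 8 (3R,4E)-3-{[tert-butyl(diphenyl)silyl]oxymethyl}-7-methylocta-4,6-dien-1-yn-3-ol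
Conditions: TBDPSCl, imidazole, CH2Cl2, 0 °C
Reagents that add atoms: tert-butyl(chloro)diphenylsilane CC(C)(C)[Si](Cl)(c1ccccc1)c1ccccc1
Why: Silylation with a bulky chlorosilane is selective for the primary over the tertiary hydroxyl.

Step 5
Reactants: 9 methyl (2R)-oxirane-2-carboxylate
Product: 10 methyl (2R)-2-hydroxypent-4-enoate
Conditions: CH2=CHMgBr, CuBr·SMe2 (cat.), THF, −78 to −40 °C
Reagents that add atoms: vinylmagnesium bromide C=C[Mg]Br
Why: Copper-catalysed Grignard opening of a glycidic ester occurs at the unsubstituted C3, so the C2–O bond and the (R) configuration of the chiral-pool epoxide are kept.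

Step 6
Reactants: 10 methyl (2R)-2-hydroxypent-4-enoate
Product: 11 (4R)-3-ethenylhepta-1,6-diene-3,4-diol
Conditions: CH2=CHMgBr (excess), THF, −78 to 0 °C
Reagents that add atoms: vinylmagnesium bromide C=C[Mg]Br
Why: Double Grignard addition to the ester (after deprotonation of the hydroxyl) builds the divinyl carbinol and leaves the existing stereocentre untouched.

Step 7
Reactants: 11 (4R)-3-ethenylhepta-1,6-diene-3,4-diol
Product: 12 (1R,2S)-2-ethenylcyclopent-3-ene-1,2-diol (cis-diol)
Conditions: second-generation Grubbs catalyst RuCl2(=CHPh)(PCy3)(SIMes) (cat.), CH2Cl2, 40 °C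
Reagents that add atoms: none
Why: Ring-closing metathesis can only form the cyclopentene, and of the two diastereotopic vinyl groups the one that leaves the remaining vinyl anti to the C1 hydroxyl (hydrogen-bonded cis-diol) should react, which sets C2 as (S), any trans-diol being removed by chromatography.

Step 8
Reactants: 12 (1R,2S)-2-ethenylcyclopent-3-ene-1,2-diol
Product: 13 (2S)-2-ethenyl-2-hydroxycyclopent-3-en-1-one
Conditions: Dess–Martin periodinane, CH2Cl2, 0 °C to rt
Reagents that add atoms: none
Why: Dess–Martin oxidation takes only the secondary alcohol, and its neutral conditions avoid both conjugation of the β,γ-alkene and an α-ketol shift.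

Step 9
Reactants: 13 (2S)-2-ethenyl-2-hydroxycyclopent-3-en-1-one
Product: 14 (2S)-2-ethenyl-2-[tri(propan-2-yl)silyloxy]cyclopent-3-en-1-one
Conditions: TIPSOTf, 2,6-lutidine, CH2Cl2, −78 to 0 °C
Reagents that add atoms: triisopropylsilyl trifluoromethanesulfonate CC(C)[Si](OS(=O)(=O)C(F)(F)F)(C(C)C)C(C)C
Why: Silyl triflate silylation reaches hindered tertiary alcohols, while the weak base lutidine should not enolise the ketone.

Step 10
Reactants: 8 (3R,4E)-3-{[tert-butyl(diphenyl)silyl]oxymethyl}-7-methylocta-4,6-dien-1-yn-3-ol; 14 (2S)-2-ethenyl-2-[tri(propan-2-yl)silyloxy]cyclopent-3-en-1-one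
Product: 16 (1S,2S)-2-ethenyl-1-[(3R,4E)-3-hydroxy-3-(TBDPS-oxymethyl)-7-methylocta-4,6-dien-1-yn-1-yl]-2-(TIPS-oxy)cyclopent-3-en-1-ol, via dilithium alkynide alkoxide 15 (not isolated)
Conditions: 8, n-BuLi (2 equiv), THF, −78 °C; LaCl3·2LiCl; then 14, −78 to −30 °C
Reagents that add atoms: none
Why: 1,2-Addition of a lanthanum-activated lithium acetylide (low basicity, against enolisation) under Felkin–Anh control, in which the bulky non-chelating OTIPS group stands perpendicular to the carbonyl and the slim nucleophile enters anti to it, places the alkynyl group cis to the vinyl group and sets C1 as (S).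

Step 11
Reactants: 16 the propargylic diol of step 10
Product: 17 (1S,2S)-2-ethenyl-1-[(1E,3R,4E)-3-hydroxy-3-(TBDPS-oxymethyl)-7-methylocta-1,4,6-trien-1-yl]-2-(TIPS-oxy)cyclopent-3-en-1-ol
Conditions: NaAlH2(OCH2CH2OMe)2 (Red-Al), THF, 0 °C to rt
Reagents that add atoms: none
Why: Hydroxyl-directed trans-hydroalumination of a but-2-yne-1,4-diol unit and protonolysis give the (E)-alkene only, while isolated alkenes, the diene and the silyl ethers are inert.

Step 12
Reactants: 17 the cis-1-alkenyl-2-vinylcyclopentenediol mono-TIPS ether of step 11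
Product: 20 (2S,3S,5E,7Z)-2-(hydroxymethyl)-3-[(2R,3E)-1-(TBDPS-oxy)-2-hydroxy-6-methylhepta-3,5-dien-2-yl]-6-(TIPS-oxy)cyclonona-5,7-dien-1-one (both ring double bonds ring-cis), via dipotassium dialkoxide 18 (not isolated), via dipotassium enolate 19 (not isolated)
Conditions: KH, 18-crown-6, THF, 0 °C to rt; then CH2O (monomeric, THF), −78 °C; AcOH quench
Reagents that add atoms: formaldehyde C=O
Why: KH and 18-crown-6 convert 17 into dialkoxide 18, whose C1 alkoxide weakens the cyclopentene C1–C2 bond and sets off a concerted, suprafacial [3,3]-sigmatropic shift that bonds the vinyl CH2 to the alkenyl CH next to the side-chain carbinol carbon and gives enolate 19. The closest known reaction type is the anionic oxy-Cope four-carbon ring expansion of 1,2-dialkenylcycloalkanols followed by capture of the regiodefined enolate by an electrophile. The nine-membered ring is closed by ring expansion (five to nine atoms) through the endo,endo boat array typical of cis-1,2-dialkenyl small rings, because either chair would force a trans double bond into a cyclononatriene, so all three ring double bonds of 19, the future cis-alkene included, are cis. The new CH stereocentre (S) is controlled by chirality transfer from C1 and C2 of the cyclopentene (both destroyed), the (E)-alkene keeping the bulky carbinol substituent outside the array. The second new stereocentre, the CH bearing CH2OH, is controlled by peripheral attack: the carbocycle covers the inner enolate face, formaldehyde enters from outside, anti to the bond just formed across the former (E)-alkene, and this gives the trans ring-fusion pattern. The step needs periselectivity, secured because the alternative 1,5-diene through the endocyclic alkene has its breaking C1–C5 bond in the nodal plane of that π bond, and it needs the silyl group to stay on O2, secured by the bulk of TIPS, so that the two future carbonyl positions emerge differentiated as enolate and silyl dienol ether.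

Step 13
Reactants: 20 the hydroxymethyl cyclononadienone of step 12
Product: 21 methylidene analogue of 20 (ring C=O replaced by C=CH2, all stereocentres unchanged in space)
Conditions: Cp2Ti(μ-CH2)(μ-Cl)AlMe2 (Tebbe reagent, excess), pyridine, THF–toluene, −40 to 0 °C
Reagents that add atoms: Tebbe reagent C[Al-]1(C)C[Ti](C2C=CC=C2)(C2C=CC=C2)[Cl+]1
Why: Tebbe methylenation uses a non-basic titanium methylidene, so the hindered, easily enolised β-hydroxy ketone is olefinated without epimerisation, retro-aldol cleavage or alkene migration, and the silyl dienol ether is inert.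

Step 14
Reactants: 21 the diol of step 13
Product: 23 trans-fused oxolane–cyclononatriene: 21 with the CH2–O–C(quaternary) ether bond closed (TIPS dienol ether and TBDPS ether retained), via primary mesylate 22 (not isolated)
Conditions: MsCl, Et3N, CH2Cl2, −30 °C; then KOt-Bu, THF, 0 °C
Reagents that add atoms: none
Why: Selective mesylation of the primary alcohol and intramolecular Williamson etherification (5-exo-tet) by the tertiary alkoxide close the oxolane without breaking the C–O bond of the quaternary stereocentre, whose (R) configuration is therefore kept.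

Step 15
Reactants: 23 the bis-silylated bicycle of step 14
Product: 24 cis-enone alcohol: the bicycle with ring C=O at the former silyl dienol ether carbon and free CH2OH
Conditions: Bu4NF, AcOH, THF, 0 °C to rt
Reagents that add atoms: none
Why: Fluoride desilylation removes both silyl groups, and the buffered cross-conjugated dienolate is protonated at its α-carbon, which gives the conjugated cis-enone directly without base-induced migration of the skipped methylidene.

Step 16
Reactants: 24 the cis-enone alcohol of step 15
Product: 25 diol: the target lacking its stearoyl group, new carbinol centre (S)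
Conditions: MeLi, CeCl3, THF, −78 °C
Reagents that add atoms: methyllithium [Li]C
Why: Organocerium 1,2-addition (non-basic, no γ-deprotonation, no 1,4-addition) should deliver methyl to the open Re face of the carbonyl, which conjugation holds close to the plane of the cis-alkene while the CH2–CH2 arc and the oxolane fold under the other face, and this sets the tertiary carbinol as (S).

Step 17
Reactants: 25 the diol of step 16; 26 octadecanoyl chloride
Product: 27 the target, CNP0274030.1
Conditions: pyridine, DMAP (cat.), CH2Cl2, 0 °C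
Reagents that add atoms: none
Why: Acylation with an acid chloride is selective for the primary hydroxyl, since the tertiary allylic alcohol is too hindered to react under these conditions.

Compound list
1 | 3-methylbut-2-enal | CC(C)=CC=O | starting material
2 | ethyl 2-oxo-3-(triphenyl-λ5-phosphanylidene)propanoate | CCOC(=O)C(=O)C=P(c1ccccc1)(c1ccccc1)c1ccccc1 | starting material
3 | ethyl (3E)-6-methyl-2-oxohepta-3,5-dienoate | CCOC(=O)C(=O)/C=C/C=C(C)C | intermediate
4 | ethynyl(trimethyl)silane | C#C[Si](C)(C)C | starting material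
5 | ethyl (2R,3E)-2-hydroxy-6-methyl-2-[(trimethylsilyl)ethynyl]hepta-3,5-dienoate | CCOC(=O)[C@](O)(C#C[Si](C)(C)C)/C=C/C=C(C)C | intermediate
6 | (2R,3E)-6-methyl-2-[(trimethylsilyl)ethynyl]hepta-3,5-diene-1,2-diol | OC[C@](O)(C#C[Si](C)(C)C)/C=C/C=C(C)C | intermediate
7 | (2R,3E)-2-ethynyl-6-methylhepta-3,5-diene-1,2-diol | OC[C@](O)(C#C)/C=C/C=C(C)C | intermediate
8 | (3R,4E)-3-{[tert-butyl(diphenyl)silyl]oxymethyl}-7-methylocta-4,6-dien-1-yn-3-ol | C#C[C@@](O)(CO[Si](c1ccccc1)(c1ccccc1)C(C)(C)C)/C=C/C=C(C)C | intermediate
9 | methyl (2R)-oxirane-2-carboxylate | COC(=O)[C@H]1CO1 | starting material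
10 | methyl (2R)-2-hydroxypent-4-enoate | COC(=O)[C@H](O)CC=C | intermediate
11 | (4R)-3-ethenylhepta-1,6-diene-3,4-diol | C=CC[C@@H](O)C(O)(C=C)C=C | intermediate
12 | (1R,2S)-2-ethenylcyclopent-3-ene-1,2-diol | O[C@@H]1CC=C[C@@]1(O)C=C | intermediate
13 | (2S)-2-ethenyl-2-hydroxycyclopent-3-en-1-one | O=C1CC=C[C@@]1(O)C=C | intermediate
14 | (2S)-2-ethenyl-2-[tri(propan-2-yl)silyloxy]cyclopent-3-en-1-one | O=C1CC=C[C@@]1(O[Si](C(C)C)(C(C)C)C(C)C)C=C | intermediate
15 | dilithium alkynide alkoxide of 8 | [Li+].[Li+].[C-]#C[C@@]([O-])(CO[Si](c1ccccc1)(c1ccccc1)C(C)(C)C)/C=C/C=C(C)C | intermediate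
16 | (1S,2S)-2-ethenyl-1-[(3R,4E)-3-hydroxy-3-(TBDPS-oxymethyl)-7-methylocta-4,6-dien-1-yn-1-yl]-2-(TIPS-oxy)cyclopent-3-en-1-ol | C=C[C@]1(O[Si](C(C)C)(C(C)C)C(C)C)C=CC[C@]1(O)C#C[C@@](O)(CO[Si](c1ccccc1)(c1ccccc1)C(C)(C)C)/C=C/C=C(C)C | intermediate
17 | (1S,2S)-2-ethenyl-1-[(1E,3R,4E)-3-hydroxy-3-(TBDPS-oxymethyl)-7-methylocta-1,4,6-trien-1-yl]-2-(TIPS-oxy)cyclopent-3-en-1-ol | C=C[C@]1(O[Si](C(C)C)(C(C)C)C(C)C)C=CC[C@]1(O)/C=C/[C@@](O)(CO[Si](c1ccccc1)(c1ccccc1)C(C)(C)C)/C=C/C=C(C)C | intermediate
18 | dipotassium dialkoxide of 17 | [K+].[K+].C=C[C@]1(O[Si](C(C)C)(C(C)C)C(C)C)C=CC[C@]1([O-])/C=C/[C@@]([O-])(CO[Si](c1ccccc1)(c1ccccc1)C(C)(C)C)/C=C/C=C(C)C | intermediate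
19 | dipotassium salt of the ring-expanded all-cis cyclononatriene enolate (side-chain alkoxide retained) | [K+].[K+].[O-]/C1=C/[C@@H]([C@@]([O-])(CO[Si](c2ccccc2)(c2ccccc2)C(C)(C)C)/C=C/C=C(C)C)C/C=C(O[Si](C(C)C)(C(C)C)C(C)C)\C=C/C1 | intermediate
20 | (2S,3S,5E,7Z)-2-(hydroxymethyl)-3-[(2R,3E)-1-(TBDPS-oxy)-2-hydroxy-6-methylhepta-3,5-dien-2-yl]-6-(TIPS-oxy)cyclonona-5,7-dien-1-one | O=C1C/C=C\C(O[Si](C(C)C)(C(C)C)C(C)C)=C/C[C@H]([C@@](O)(CO[Si](c2ccccc2)(c2ccccc2)C(C)(C)C)/C=C/C=C(C)C)[C@H]1CO | intermediate
21 | methylidene analogue of 20 (C=O replaced by C=CH2) | C=C1C/C=C\C(O[Si](C(C)C)(C(C)C)C(C)C)=C/C[C@H]([C@@](O)(CO[Si](c2ccccc2)(c2ccccc2)C(C)(C)C)/C=C/C=C(C)C)[C@H]1CO | intermediate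
22 | primary methanesulfonate of 21 | C=C1C/C=C\C(O[Si](C(C)C)(C(C)C)C(C)C)=C/C[C@H]([C@@](O)(CO[Si](c2ccccc2)(c2ccccc2)C(C)(C)C)/C=C/C=C(C)C)[C@H]1COS(C)(=O)=O | intermediate
23 | trans-fused oxolane–cyclononatriene with TIPS dienol ether and TBDPS ether | C=C1C/C=C\C(O[Si](C(C)C)(C(C)C)C(C)C)=C/C[C@H]2[C@H]1CO[C@@]2(/C=C/C=C(C)C)CO[Si](c1ccccc1)(c1ccccc1)C(C)(C)C | intermediate
24 | trans-fused bicyclic cis-enone with free CH2OH | C=C1C/C=C\C(=O)CC[C@H]2[C@H]1CO[C@@]2(/C=C/C=C(C)C)CO | intermediate
25 | destearoyl target (primary and tertiary alcohol) | C=C1C/C=C\[C@@](C)(O)CC[C@H]2[C@H]1CO[C@@]2(/C=C/C=C(C)C)CO | intermediate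
26 | octadecanoyl chloride | CCCCCCCCCCCCCCCCCC(=O)Cl | starting material
27 | CNP0274030.1 | C=C1C/C=C\[C@@](C)(O)CC[C@H]2[C@H]1CO[C@@]2(/C=C/C=C(C)C)COC(=O)CCCCCCCCCCCCCCCCC | target

Total step count: 17. Longest linear sequence: 13 steps (9 to 27, steps 5–17).

Steps most likely to fail

Step 12.
- Part of the material may rearrange through a chair-like array, which would form the new bond on the other alkene face.
- A silyl group may wander to a neighbouring alkoxide.
- Proton transfer from the acidic ring CH2 between ketone and alkene may quench the enolate before the aldol capture.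

The fallback avoids alkoxides altogether and sets out from 17. Both tertiary hydroxyls would be capped with 1-(trimethylsilyl)imidazole to give the bis(trimethylsilyl) ether F1. Its neutral thermal siloxy-Cope rearrangement (decalin, about 200 °C) should give the bis(silyl enol ether) F2. A Mukaiyama aldol reaction of the more reactive trimethylsilyl enol ether with aqueous formaldehyde and Sc(OTf)3, which also strips the tertiary trimethylsilyl ether, comes back to the route at 20.

Step 16. The facial selectivity rests on the conformation of a flexible nine-membered enone and may be poor or reversed. The doubly allylic CH2 may also be deprotonated. The fallback replaces substrate control by catalyst control. It sets out from 24 and uses enantioselective methyl transfer from Me2Zn with Ti(OiPr)4 and a chiral trans-cyclohexane-1,2-diamine bis(sulfonamide) diol ligand, a known method for tertiary allylic alcohols from cyclic enones. The ligand antipode would be chosen for Re-face delivery. It comes back at 25 and makes no new compound (F0).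

Step 10. The β,γ-unsaturated, α-quaternary ketone may be enolised instead of attacked, facial selectivity may erode, and the very hindered alkyne may then resist hydroalumination in step 11. The fallback changes the nucleophile class and sets out from 8. Hydrostannation (Bu3SnH, PdCl2(PPh3)2 cat.) should give the (E)-vinylstannane F3. Tin–lithium exchange with n-BuLi and transmetalation to CeCl3 give a non-basic alkenylcerium reagent. Its addition to 14 comes back to the route directly at 17 and bypasses 16.

Further compounds
F1 | step 12 | bis(trimethylsilyl) ether of 17 | C=C[C@]1(O[Si](C(C)C)(C(C)C)C(C)C)C=CC[C@]1(O[Si](C)(C)C)/C=C/[C@@](O[Si](C)(C)C)(CO[Si](c1ccccc1)(c1ccccc1)C(C)(C)C)/C=C/C=C(C)C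
F2 | step 12 | ring-expanded all-cis cyclononatriene with trimethylsilyl enol ether, TIPS dienol ether and tertiary O-TMS group | C[Si](C)(C)O/C1=C/[C@@H]([C@@](O[Si](C)(C)C)(CO[Si](c2ccccc2)(c2ccccc2)C(C)(C)C)/C=C/C=C(C)C)C/C=C(O[Si](C(C)C)(C(C)C)C(C)C)\C=C/C1
F0 | step 16 | none | none
F3 | step 10 | (1E,3R,4E)-3-(TBDPS-oxymethyl)-7-methyl-1-(tributylstannyl)octa-1,4,6-trien-3-ol | CCCC[Sn](CCCC)(CCCC)/C=C/[C@@](O)(CO[Si](c1ccccc1)(c1ccccc1)C(C)(C)C)/C=C/C=C(C)C
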